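**Retrosynthetic overview**

1. The strategy rests on ring B (cyclohexane C1–C6): the C1 hydroxyl and the C4 chlorine are cis-1,4 and the C5 bromine is trans to both. This is the pattern left when a C1–O–C4 ether bridge is opened at C4 with retention, so the target is traced back (acetate off, C4–Cl ⇐ C4–O) to bromoether 21, a 3-bromo-4-methyl-7-oxabicyclo[2.2.1]heptane.
2. 21 ⇒ cyclohexenol 20 by transannular bromoetherification (C4–O and C5–Br bonds, one new ring, C4 and C5 stereocentres).
3. Ring B of 20 ⇒ ring-closing metathesis of diene 18 ⇒ chelation-controlled allylation of β-hydroxy ketone 16 ⇒ Grignard opening of β-lactone 13.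
4. Ring A: C3′ bromide by inversion of a triflate on the lactone (13 ⇐ 11), quaternary C1′ by Fráter–Seebach methylation, C5′ oxygen by conjugate borylation, C3′ carbinol by CBS reduction of 2,2-dimethylcyclopentane-1,3-dione 1.
5. Order of ring formation: ring A (bought as the dione), temporary β-lactone, ring B (metathesis), temporary oxygen bridge (bromoetherification, opened again one step later).

Key step: step 14

Remark on the chemistry: ring A is numbered C1′ (quaternary carbon bonded to ring B), C2′ (CMe2), C3′ (CHBr), C4′, C5′ (CHOH) and ring B C1 (carbinol) to C6 (C4 = CMeCl, C5 = CHBr). These locants are used in the Why lines for all intermediates, whatever the systematic numbering of their names. The facial sense of the CBS reduction is assigned from the usual model.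

**Route**

Step 1
Reactants: 1 2,2-dimethylcyclopentane-1,3-dione
Product: 2 (R)-3-hydroxy-2,2-dimethylcyclopentan-1-one
Conditions: (S)-2-methyl-CBS-oxazaborolidine (10 mol %), BH3·SMe2 (0.6 equiv), THF, −20 °C; MeOH quench
Reagents that add atoms: none
Why: Corey–Bakshi–Shibata reduction of one of the two homotopic carbonyl groups, in which the quaternary C2′ plays the large substituent so that hydride should be delivered to the face giving the (R)-carbinol (the future C3′, opposite in configuration to the bromide), while the substoichiometric borane limits reduction of the second carbonyl.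

Step 2
Reactants: 2 (R)-3-hydroxy-2,2-dimethylcyclopentan-1-one
Product: 3 (R)-3-[(tert-butyldimethylsilyl)oxy]-2,2-dimethylcyclopentan-1-one
Conditions: TBSCl, imidazole, DMF, rt
Reagents that add atoms: tert-butyldimethylsilyl chloride, CC(C)(C)[Si](C)(C)Cl
Why: Routine silyl ether formation; the bulky silyl group later shields one ring face, and the β-silyloxy ketone cannot eliminate because the carbon between the two functions is quaternary.

Step 3
Reactants: 3 (R)-3-[(tert-butyldimethylsilyl)oxy]-2,2-dimethylcyclopentan-1-one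
Product: 4 (R)-4-[(tert-butyldimethylsilyl)oxy]-5,5-dimethylcyclopent-1-en-1-yl trifluoromethanesulfonate
Conditions: KN(SiMe3)2, PhNTf2, THF, −78 °C
Reagents that add atoms: N-phenylbis(trifluoromethanesulfonimide), O=S(=O)(N(c1ccccc1)S(=O)(=O)C(F)(F)F)C(F)(F)F
Why: Kinetic enolate formation and O-triflation (enol triflate synthesis); the ketone has a single enolisable position, so one regioisomer forms.

Step 4
Reactants: 4 (R)-4-[(tert-butyldimethylsilyl)oxy]-5,5-dimethylcyclopent-1-en-1-yl trifluoromethanesulfonate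
Product: 5 2-(trimethylsilyl)ethyl (R)-4-[(tert-butyldimethylsilyl)oxy]-5,5-dimethylcyclopent-1-ene-1-carboxylate
Conditions: Pd(OAc)2 (5 mol %), dppp (6 mol %), CO (1 atm), Me3SiCH2CH2OH (5 equiv), Et3N, DMF, 70 °C
Reagents that add atoms: carbon monoxide, [C-]#[O+]; 2-(trimethylsilyl)ethanol, C[Si](C)(C)CCO
Why: Palladium-catalysed alkoxycarbonylation of the enol triflate (oxidative addition, CO insertion, alcoholysis) installs the future C1 carbon as an ester whose 2-(trimethylsilyl)ethyl group can later be removed without attack at the hindered acyl carbon.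

Step 5
Reactants: 5 2-(trimethylsilyl)ethyl (R)-4-[(tert-butyldimethylsilyl)oxy]-5,5-dimethylcyclopent-1-ene-1-carboxylate
Product: 7 2-(trimethylsilyl)ethyl (3R,5R)-3-[(tert-butyldimethylsilyl)oxy]-5-hydroxy-2,2-dimethylcyclopentane-1-carboxylate (C1 epimers), via pinacol boronate 6 (not isolated)
Conditions: CuCl (5 mol %), NaOt-Bu (10 mol %), Xantphos (5 mol %), B2pin2 (1.1 equiv), MeOH (2 equiv), THF, rt; then NaBO3·4H2O, THF–H2O, rt
Reagents that add atoms: bis(pinacolato)diboron, CC1(C)OB(OC1(C)C)B1OC(C)(C)C(C)(C)O1 (boron of 6); sodium perborate, [Na+].[Na+].O[B-]1(O)OO[B-](O)(O)OO1 (hydroxyl oxygen of 7)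
Why: Copper-catalysed conjugate borylation of the enoate followed by stereoretentive oxidation of the C–B bond; the bulky borylcopper species should add to C5′ on the ring face anti to the C3′ silyl ether, placing the new hydroxyl trans to it, and the C1′ configuration does not matter because it is erased in step 6.

Step 6
Reactants: 7 2-(trimethylsilyl)ethyl (3R,5R)-3-[(tert-butyldimethylsilyl)oxy]-5-hydroxy-2,2-dimethylcyclopentane-1-carboxylate (C1 epimers)
Product: 9 2-(trimethylsilyl)ethyl (1S,3R,5R)-3-[(tert-butyldimethylsilyl)oxy]-5-hydroxy-1,2,2-trimethylcyclopentane-1-carboxylate, via dilithium alkoxide enolate 8 (not isolated)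
Conditions: LiN(i-Pr)2 (2.3 equiv), THF, −78 → −20 °C; MeI, DMPU, −78 → 0 °C
Reagents that add atoms: lithium diisopropylamide, [Li+].CC(C)[N-]C(C)C (lithium of 8); iodomethane, CI
Why: Fráter–Seebach alkylation: the lithium-chelated alkoxide–enolate dianion is methylated on the face anti to the C5′ alkoxide, which should set the quaternary C1′ with methyl trans and ester cis to the hydroxyl and makes both C1′ epimers of 7 converge.

Step 7
Reactants: 9 2-(trimethylsilyl)ethyl (1S,3R,5R)-3-[(tert-butyldimethylsilyl)oxy]-5-hydroxy-1,2,2-trimethylcyclopentane-1-carboxylate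
Product: 10 (1S,3R,5R)-3,5-dihydroxy-1,2,2-trimethylcyclopentane-1-carboxylic acid
Conditions: Bu4NF (4 equiv), THF, rt → 50 °C; 1 M HCl work-up
Reagents that add atoms: none
Why: Fluoride attacks silicon, so the 2-(trimethylsilyl)ethyl ester fragments to carboxylate, ethylene and fluorosilane without attack at the hindered carbonyl, and the same reagent cleaves the silyl ether.

Step 8
Reactants: 10 (1S,3R,5R)-3,5-dihydroxy-1,2,2-trimethylcyclopentane-1-carboxylic acid
Product: 11 (1S,3R,5R)-3-hydroxy-1,2,2-trimethyl-6-oxabicyclo[3.2.0]heptan-7-one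
Conditions: bis(2-oxo-3-oxazolidinyl)phosphinic chloride (BOP-Cl), Et3N, CH2Cl2, 0 °C → rt
Reagents that add atoms: none
Why: Carboxyl activation and β-lactonisation of the cis β-hydroxy acid; only the C5′ hydroxyl is cis to the carboxyl group, so the trans C3′ hydroxyl cannot lactonise and stays free.

Step 9
Reactants: 11 (1S,3R,5R)-3-hydroxy-1,2,2-trimethyl-6-oxabicyclo[3.2.0]heptan-7-one
Product: 13 (1S,3S,5R)-3-bromo-1,2,2-trimethyl-6-oxabicyclo[3.2.0]heptan-7-one, via secondary triflate 12 (not isolated)
Conditions: Tf2O, pyridine, CH2Cl2, −30 → 0 °C; then Bu4NBr, toluene, 0 °C → rt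
Reagents that add atoms: trifluoromethanesulfonic anhydride, O=S(=O)(OS(=O)(=O)C(F)(F)F)C(F)(F)F (triflyl group of 12); tetrabutylammonium bromide, CCCC[N+](CCCC)(CCCC)CCCC.[Br-]
Why: SN2 displacement of the secondary triflate by bromide with inversion sets the C3′ bromide cis to the C5′ oxygen; here the C5′ oxygen and the acyl carbon are pinned back in the four-membered lactone, so neither can attack the rear of C3′ (which an open ester, ketone or tertiary alcohol on C1′ would do in a 5-exo mode) and the path of bromide is as open as it can be, while the non-polar medium disfavours ionisation and methyl shift.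

Step 10
Reactants: 13 (1S,3S,5R)-3-bromo-1,2,2-trimethyl-6-oxabicyclo[3.2.0]heptan-7-one; 14 4-bromo-2-methylbut-1-ene
Product: 16 1-[(1S,3S,5R)-3-bromo-5-hydroxy-1,2,2-trimethylcyclopentyl]-4-methylpent-4-en-1-one, via (3-methylbut-3-en-1-yl)magnesium bromide 15 (not isolated)
Conditions: 14, Mg, THF, rt; then 13, THF, −78 °C; aq. NH4Cl
Reagents that add atoms: magnesium, [Mg] (metal of 15)
Why: Acyl substitution of the strained β-lactone by the Grignard reagent (acyl C–O cleavage) frees the C5′ alkoxide and gives the ketone, which is flanked by a quaternary carbon and held as a magnesium chelate so that a second addition of the primary Grignard reagent should be slow at −78 °C; the secondary bromide is inert to Grignard reagents at this temperature.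

Step 11
Reactants: 16 1-[(1S,3S,5R)-3-bromo-5-hydroxy-1,2,2-trimethylcyclopentyl]-4-methylpent-4-en-1-one; 17 allylmagnesium bromide
Product: 18 (4R)-4-[(1S,3S,5R)-3-bromo-5-hydroxy-1,2,2-trimethylcyclopentyl]-7-methylocta-1,7-dien-4-ol
Conditions: CH2=CHCH2MgBr (3 equiv), THF, −78 °C; aq. NH4Cl
Reagents that add atoms: none
Why: Chelation-controlled Grignard addition: the first equivalent forms the C5′ magnesium alkoxide, which holds the carbonyl oxygen syn to C5′–O in a six-membered chelate, and allyl then adds to the carbonyl face flanked by the C1′ methyl rather than by the C2′ quaternary carbon (the Felkin–Anh sense as well), which should give the (R)-carbinol and so decides on which arm of ring B the alkene will lie.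

Step 12
Reactants: 18 (4R)-4-[(1S,3S,5R)-3-bromo-5-hydroxy-1,2,2-trimethylcyclopentyl]-7-methylocta-1,7-dien-4-ol
Product: 19 (1R)-1-[(1S,3S,5R)-3-bromo-5-hydroxy-1,2,2-trimethylcyclopentyl]-4-methylcyclohex-3-en-1-ol
Conditions: second-generation Grubbs catalyst RuCl2(=CHPh)(H2IMes)(PCy3) (5 mol %), CH2Cl2 (0.01 M), 40 °C
Reagents that add atoms: none
Why: Ring-closing metathesis between the monosubstituted and the 1,1-disubstituted alkene closes ring B as the trisubstituted cyclohexene, driven by loss of ethylene; no stereocentre is touched.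

Step 13
Reactants: 19 (1R)-1-[(1S,3S,5R)-3-bromo-5-hydroxy-1,2,2-trimethylcyclopentyl]-4-methylcyclohex-3-en-1-ol
Product: 20 (1R,2S,4S)-4-bromo-2-[(1R)-1-hydroxy-4-methylcyclohex-3-en-1-yl]-2,3,3-trimethylcyclopentyl acetate
Conditions: Ac2O, pyridine, DMAP (cat.), CH2Cl2, rt
Reagents that add atoms: acetic anhydride, CC(=O)OC(C)=O
Why: DMAP-catalysed acylation of the secondary C5′ hydroxyl, while the tertiary C1 hydroxyl next to a quaternary carbon is too hindered to react and stays free for the key step.

Step 14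
Reactants: 20 (1R,2S,4S)-4-bromo-2-[(1R)-1-hydroxy-4-methylcyclohex-3-en-1-yl]-2,3,3-trimethylcyclopentyl acetate
Product: 21 (1R,2S,4S)-4-bromo-2-[(1R,3S,4S)-3-bromo-4-methyl-7-oxabicyclo[2.2.1]heptan-1-yl]-2,3,3-trimethylcyclopentyl acetate
Conditions: NBS (1.1 equiv), CH2Cl2, 0 °C, dark
Reagents that add atoms: N-bromosuccinimide, O=C1CCC(=O)N1Br
Why: NBS transfers Br+ reversibly to either face of the C4=C5 alkene, but only the bromonium ion anti to the C1 hydroxyl is trapped, because the tethered oxygen can reach C4 solely from its own ring face through a boat conformer in which ring A takes the outward bowsprit position. The closest known reaction type is the transannular halo-etherification of 4-substituted cyclohex-3-en-1-ols to 2-endo-halo-7-oxabicyclo[2.2.1]heptanes (1,4-cineole series). The one new ring closes by 5-exo attack of oxygen on C4 (ring O–C1–C2–C3–C4 with C5 outside; seen through the other bridge the same bond is 5-endo). C4 is fixed by the tether, since the new C4–O bond must lie cis to the C1–O bond, and C5 is fixed by anti opening of the bromonium ion, which puts bromine trans to the bridge (endo). The step needs site selectivity (oxygen to the tertiary C4, secured by Markovnikov opening and by the only bridge that geometry allows), face selectivity (secured by the tether) and chemoselectivity (secured by the C5′ acetate, which masks the only other hydroxyl and whose carbonyl is too far from the alkene to compete).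

Step 15
Reactants: 21 (1R,2S,4S)-4-bromo-2-[(1R,3S,4S)-3-bromo-4-methyl-7-oxabicyclo[2.2.1]heptan-1-yl]-2,3,3-trimethylcyclopentyl acetate
Product: 22 (1R,2S,4S)-4-bromo-2-[(1R,3S,4S)-3-bromo-4-chloro-1-hydroxy-4-methylcyclohexyl]-2,3,3-trimethylcyclopentyl acetate
Conditions: TiCl4 (2.2 equiv), CH2Cl2, −78 → −30 °C; aq. NaHCO3
Reagents that add atoms: titanium tetrachloride, Cl[Ti](Cl)(Cl)Cl
Why: Lewis-acid ether cleavage of the cineole type: with the acetate carbonyl tied up by the first equivalent of TiCl4, titanium on the bridge oxygen should let the tertiary C4–O bond ionise with anchimeric assistance from the anti (endo) C5 bromine, and chloride then opens the bromonium ion at the tertiary C4 on the face the oxygen has left, so chlorine replaces oxygen with net retention, ends cis to the C1 hydroxyl, and bromine stays on C5.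

Step 16
Reactants: 22 (1R,2S,4S)-4-bromo-2-[(1R,3S,4S)-3-bromo-4-chloro-1-hydroxy-4-methylcyclohexyl]-2,3,3-trimethylcyclopentyl acetate
Product: 23 (1R,3S,4S)-3-bromo-1-[(1S,3S,5R)-3-bromo-5-hydroxy-1,2,2-trimethylcyclopentyl]-4-chloro-4-methylcyclohexan-1-ol (CNP0158757.1)
Conditions: K2CO3 (0.5 equiv), MeOH, rt
Reagents that add atoms: none
Why: Base-catalysed transesterification (methanolysis) removes the hindered secondary acetate; carbonate in methanol at room temperature should be too weak a base to eliminate or displace the secondary bromides or the tertiary chloride.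

**Compound list**

1 | 2,2-dimethylcyclopentane-1,3-dione | CC1(C)C(=O)CCC1=O | starting material
2 | (R)-3-hydroxy-2,2-dimethylcyclopentan-1-one | CC1(C)[C@H](O)CCC1=O | intermediate
3 | (R)-3-[(tert-butyldimethylsilyl)oxy]-2,2-dimethylcyclopentan-1-one | CC1(C)[C@H](O[Si](C)(C)C(C)(C)C)CCC1=O | intermediate
4 | (R)-4-[(tert-butyldimethylsilyl)oxy]-5,5-dimethylcyclopent-1-en-1-yl trifluoromethanesulfonate | CC1(C)[C@H](O[Si](C)(C)C(C)(C)C)CC=C1OS(=O)(=O)C(F)(F)F | intermediate
5 | 2-(trimethylsilyl)ethyl (R)-4-[(tert-butyldimethylsilyl)oxy]-5,5-dimethylcyclopent-1-ene-1-carboxylate | CC1(C)[C@H](O[Si](C)(C)C(C)(C)C)CC=C1C(=O)OCC[Si](C)(C)C | intermediate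
6 | 2-(trimethylsilyl)ethyl (3R,5R)-3-[(tert-butyldimethylsilyl)oxy]-2,2-dimethyl-5-(4,4,5,5-tetramethyl-1,3,2-dioxaborolan-2-yl)cyclopentane-1-carboxylate (C1 epimers) | CC1(C)[C@H](O[Si](C)(C)C(C)(C)C)C[C@@H](B2OC(C)(C)C(C)(C)O2)C1C(=O)OCC[Si](C)(C)C | intermediate
7 | 2-(trimethylsilyl)ethyl (3R,5R)-3-[(tert-butyldimethylsilyl)oxy]-5-hydroxy-2,2-dimethylcyclopentane-1-carboxylate (C1 epimers) | CC1(C)[C@H](O[Si](C)(C)C(C)(C)C)C[C@@H](O)C1C(=O)OCC[Si](C)(C)C | intermediate
8 | dilithium alkoxide ester enolate of 7 | [Li+].[Li+].CC1(C)[C@H](O[Si](C)(C)C(C)(C)C)C[C@@H]([O-])C1=C([O-])OCC[Si](C)(C)C | intermediate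
9 | 2-(trimethylsilyl)ethyl (1S,3R,5R)-3-[(tert-butyldimethylsilyl)oxy]-5-hydroxy-1,2,2-trimethylcyclopentane-1-carboxylate | CC1(C)[C@H](O[Si](C)(C)C(C)(C)C)C[C@@H](O)[C@@]1(C)C(=O)OCC[Si](C)(C)C | intermediate
10 | (1S,3R,5R)-3,5-dihydroxy-1,2,2-trimethylcyclopentane-1-carboxylic acid | CC1(C)[C@H](O)C[C@@H](O)[C@@]1(C)C(O)=O | intermediate
11 | (1S,3R,5R)-3-hydroxy-1,2,2-trimethyl-6-oxabicyclo[3.2.0]heptan-7-one | CC1(C)[C@H](O)C[C@H]2OC(=O)[C@@]12C | intermediate
12 | (1S,3R,5R)-1,2,2-trimethyl-7-oxo-6-oxabicyclo[3.2.0]heptan-3-yl trifluoromethanesulfonate | CC1(C)[C@H](OS(=O)(=O)C(F)(F)F)C[C@H]2OC(=O)[C@@]12C | intermediate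
13 | (1S,3S,5R)-3-bromo-1,2,2-trimethyl-6-oxabicyclo[3.2.0]heptan-7-one | CC1(C)[C@@H](Br)C[C@H]2OC(=O)[C@@]12C | intermediate
14 | 4-bromo-2-methylbut-1-ene | CC(=C)CCBr | starting material
15 | (3-methylbut-3-en-1-yl)magnesium bromide | CC(=C)CC[Mg]Br | intermediate
16 | 1-[(1S,3S,5R)-3-bromo-5-hydroxy-1,2,2-trimethylcyclopentyl]-4-methylpent-4-en-1-one | CC1(C)[C@@H](Br)C[C@@H](O)[C@@]1(C)C(=O)CCC(C)=C | intermediate
17 | allylmagnesium bromide | C=CC[Mg]Br | starting material
18 | (4R)-4-[(1S,3S,5R)-3-bromo-5-hydroxy-1,2,2-trimethylcyclopentyl]-7-methylocta-1,7-dien-4-ol | CC1(C)[C@@H](Br)C[C@@H](O)[C@@]1(C)[C@@](CC=C)(O)CCC(C)=C | intermediate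
19 | (1R)-1-[(1S,3S,5R)-3-bromo-5-hydroxy-1,2,2-trimethylcyclopentyl]-4-methylcyclohex-3-en-1-ol | CC1(C)[C@@H](Br)C[C@@H](O)[C@@]1(C)[C@@]1(O)CCC(C)=CC1 | intermediate
20 | (1R,2S,4S)-4-bromo-2-[(1R)-1-hydroxy-4-methylcyclohex-3-en-1-yl]-2,3,3-trimethylcyclopentyl acetate | CC1(C)[C@@H](Br)C[C@@H](OC(C)=O)[C@@]1(C)[C@@]1(O)CCC(C)=CC1 | intermediate
21 | (1R,2S,4S)-4-bromo-2-[(1R,3S,4S)-3-bromo-4-methyl-7-oxabicyclo[2.2.1]heptan-1-yl]-2,3,3-trimethylcyclopentyl acetate | CC1(C)[C@@H](Br)C[C@@H](OC(C)=O)[C@@]1(C)[C@@]12CC[C@](C)(O2)[C@@H](Br)C1 | intermediate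
22 | (1R,2S,4S)-4-bromo-2-[(1R,3S,4S)-3-bromo-4-chloro-1-hydroxy-4-methylcyclohexyl]-2,3,3-trimethylcyclopentyl acetate | CC1(C)[C@@H](Br)C[C@@H](OC(C)=O)[C@@]1(C)[C@@]1(O)CC[C@](C)(Cl)[C@@H](Br)C1 | intermediate
23 | (1R,3S,4S)-3-bromo-1-[(1S,3S,5R)-3-bromo-5-hydroxy-1,2,2-trimethylcyclopentyl]-4-chloro-4-methylcyclohexan-1-ol | CC1(C)[C@@H](Br)C[C@@H](O)[C@@]1(C)[C@@]1(O)CC[C@](C)(Cl)[C@@H](Br)C1 | target

**Step count and risks**

Total step count: 16. Longest linear sequence: 16 steps (1 → 23); the two Grignard partners are a commercial solution (17) and a reagent made in the flask from commercial 14.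

The three steps most likely to fail:

Step 9 (bromide for triflate at C3′). The substitution takes place at a secondary carbon next to a quaternary one, with bromide entering on the concave face of the bicyclic lactone. Elimination toward C4′, ionisation with methyl migration, opening of the lactone at C5′ by bromide, or slow epimerisation of the product by bromide exchange may outrun clean inversion.
Fallback: the substitution is moved to the simplest substrate, setting out from 2 and returning at 13.
- Tf2O/pyridine converts 2 into (R)-2,2-dimethyl-3-oxocyclopentyl trifluoromethanesulfonate F1, and Bu4NBr in toluene should give (S)-3-bromo-2,2-dimethylcyclopentan-1-one F2. Here the reacting carbon has no cis-1,3 substituents and the nearby carbonyl disfavours ionisation.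
- The chemistry of steps 3 and 4 then leads to (S)-4-bromo-5,5-dimethylcyclopent-1-en-1-yl trifluoromethanesulfonate F3 and 2-(trimethylsilyl)ethyl (S)-4-bromo-5,5-dimethylcyclopent-1-ene-1-carboxylate F4.
- Boron would now add anti to bromine, so conjugate borylation serves only to oxygenate C5′: the boronate mixture F5 is oxidised to the hydroxy ester mixture F6, and Dess–Martin periodinane gives the β-keto ester 2-(trimethylsilyl)ethyl (3S)-3-bromo-2,2-dimethyl-5-oxocyclopentane-1-carboxylate F7.
- Hydrogenation with RuCl2[(R)-BINAP] (H2, CH2Cl2) should set the C5′ carbinol by catalyst control, giving 2-(trimethylsilyl)ethyl (3S,5R)-3-bromo-5-hydroxy-2,2-dimethylcyclopentane-1-carboxylate F8.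
- Fráter–Seebach methylation through the dilithium alkoxide enolate F9 (methyl now anti to both the alkoxide and the bromine) gives 2-(trimethylsilyl)ethyl (1S,3S,5R)-3-bromo-5-hydroxy-1,2,2-trimethylcyclopentane-1-carboxylate F10. Bu4NF gives (1S,3S,5R)-3-bromo-5-hydroxy-1,2,2-trimethylcyclopentane-1-carboxylic acid F11, and BOP-Cl closes the lactone to 13.

Step 10 (Grignard opening of the β-lactone). The ketone may take up a second equivalent of the Grignard reagent, or magnesium bromide may open the lactone at C5′ (alkyl C–O cleavage) instead of the acyl carbon being attacked.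
Fallback: the acyl group is first transferred to a Weinreb amide, setting out from 13 and returning at 16. MeNH(OMe)·HCl with Me2AlCl should open the lactone at the acyl carbon to (1S,3S,5R)-3-bromo-5-hydroxy-N-methoxy-N,1,2,2-tetramethylcyclopentane-1-carboxamide F12. Grignard reagent 15 (excess, 0 °C) then gives 16 through the stable five-membered magnesium chelate, which cannot take up a second equivalent.

Step 15 (chlorinolysis of the ether bridge). Both bridge carbons are tertiary, so heterolysis of the C1–O bond may compete with the bromine-assisted heterolysis of the C4–O bond and lead to rearrangement or elimination at C1. The bromonium ion may also lose a proton, or be opened at C5 with bromine migration.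
Fallback: the C4 oxygen is brought in as an epoxide and activated by a bimolecular reagent, so that the C1 oxygen is never activated; this sets out from 20 and returns at 22.
- VO(acac)2/t-BuOOH should epoxidise C4=C5 on the face of the directing C1 hydroxyl, giving the syn-epoxy alcohol (C4–C5 epoxide of 20 cis to the C1 hydroxyl) F13.
- Li2NiBr4 in THF should open the epoxide at the secondary C5 with inversion, giving the bromohydrin (C4 hydroxyl analogue of 22) F14, with bromine trans and the C4 hydroxyl cis to the C1 hydroxyl.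
- SOCl2 in Et2O without base should esterify only the less hindered C4 hydroxyl. The chlorosulfite ionises with participation of the anti bromine and chloride returns to the same face, giving 22 with retention.

**Further compounds**

F1 | step 9 | (R)-2,2-dimethyl-3-oxocyclopentyl trifluoromethanesulfonate | CC1(C)[C@H](OS(=O)(=O)C(F)(F)F)CCC1=O
F2 | step 9 | (S)-3-bromo-2,2-dimethylcyclopentan-1-one | CC1(C)[C@@H](Br)CCC1=O
F3 | step 9 | (S)-4-bromo-5,5-dimethylcyclopent-1-en-1-yl trifluoromethanesulfonate | CC1(C)[C@@H](Br)CC=C1OS(=O)(=O)C(F)(F)F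
F4 | step 9 | 2-(trimethylsilyl)ethyl (S)-4-bromo-5,5-dimethylcyclopent-1-ene-1-carboxylate | CC1(C)[C@@H](Br)CC=C1C(=O)OCC[Si](C)(C)C
F5 | step 9 | 2-(trimethylsilyl)ethyl (3S)-3-bromo-2,2-dimethyl-5-(4,4,5,5-tetramethyl-1,3,2-dioxaborolan-2-yl)cyclopentane-1-carboxylate (C1 and C5 epimers) | CC1(C)[C@@H](Br)CC(B2OC(C)(C)C(C)(C)O2)C1C(=O)OCC[Si](C)(C)C
F6 | step 9 | 2-(trimethylsilyl)ethyl (3S)-3-bromo-5-hydroxy-2,2-dimethylcyclopentane-1-carboxylate (C1 and C5 epimers) | CC1(C)[C@@H](Br)CC(O)C1C(=O)OCC[Si](C)(C)C
F7 | step 9 | 2-(trimethylsilyl)ethyl (3S)-3-bromo-2,2-dimethyl-5-oxocyclopentane-1-carboxylate | CC1(C)[C@@H](Br)CC(=O)C1C(=O)OCC[Si](C)(C)C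
F8 | step 9 | 2-(trimethylsilyl)ethyl (3S,5R)-3-bromo-5-hydroxy-2,2-dimethylcyclopentane-1-carboxylate (C1 epimers) | CC1(C)[C@@H](Br)C[C@@H](O)C1C(=O)OCC[Si](C)(C)C
F9 | step 9 | dilithium alkoxide ester enolate of F8 | [Li+].[Li+].CC1(C)[C@@H](Br)C[C@@H]([O-])C1=C([O-])OCC[Si](C)(C)C
F10 | step 9 | 2-(trimethylsilyl)ethyl (1S,3S,5R)-3-bromo-5-hydroxy-1,2,2-trimethylcyclopentane-1-carboxylate | CC1(C)[C@@H](Br)C[C@@H](O)[C@@]1(C)C(=O)OCC[Si](C)(C)C
F11 | step 9 | (1S,3S,5R)-3-bromo-5-hydroxy-1,2,2-trimethylcyclopentane-1-carboxylic acid | CC1(C)[C@@H](Br)C[C@@H](O)[C@@]1(C)C(O)=O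
F12 | step 10 | (1S,3S,5R)-3-bromo-5-hydroxy-N-methoxy-N,1,2,2-tetramethylcyclopentane-1-carboxamide | CC1(C)[C@@H](Br)C[C@@H](O)[C@@]1(C)C(=O)N(C)OC
F13 | step 15 | C4–C5 epoxide of 20 on the ring B face cis to the C1 hydroxyl (5′-acetate) | CC1(C)[C@@H](Br)C[C@@H](OC(C)=O)[C@@]1(C)[C@@]1(O)CC[C@]2(C)O[C@@H]2C1
F14 | step 15 | C4 hydroxyl analogue of 22 (C4 tertiary alcohol cis to the C1 hydroxyl, C5 bromide trans, 5′-acetate) | CC1(C)[C@@H](Br)C[C@@H](OC(C)=O)[C@@]1(C)[C@@]1(O)CC[C@](C)(O)[C@@H](Br)C1
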